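**Retrosynthetic overview**
1. Endgame: the formyl group (Rieche) and the isovaleryl group (Friedel–Crafts) go on last; before that, the benzylic C=O of a pentacyclic benzoxepinone is taken down to CH2 and two benzyl ethers are removed.
2. Key disconnection: the bond between the CH bridgehead (C4) and the CMe2 bridge (C7) of the bornane, together with C5–C6, is opened to a gem-dimethylcyclopropane (C1–C6–C7) fused to the oxepinone and an allyl group on C2. Forward, a SmI2-catalysed ketyl radical relay (strain-release formal 3+2) builds both carbocycles of the bornane in one operation.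
3. Enabling feature: the benzylic carbon of the oxepine ring is carried as a ketone, so ring C1–C6–C7 is an aryl cyclopropyl ketone whose C6–C7 bond breaks on one-electron reduction; the allyl group on C2 places its internal carbon (C4) five atoms from the C7 radical.
4. The precursor comes from an intramolecular SNAr (oxepinone ring), a reagent-controlled allylboration (C2), addition of an ortho-fluoroaryllithium to a cyclopropane-fused lactone, and an asymmetric intramolecular cyclopropanation (C1).
5. Order of ring formation: cyclopropane and lactone (step 3), oxepinone (step 9), then both five-membered rings and the six-membered ring of the bornane with loss of the cyclopropane (step 10).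

Key step: step 10

Remark on numbering: bornane locants are used for the terpene part at every stage (C1 methyl-bearing bridgehead, C2 oxygen-bearing carbon, C3, C4 CH bridgehead, C5, C6 carbon bonded to the benzylic carbon, C7 CMe2).
Assumption: the sense of induction in step 3 is taken to follow that of prenyl and methallyl diazoacetates with the same catalyst series; if it were the reverse, the 4R catalyst would be used.

**Route**

Step 1
Reactants: 1 2,3-dimethylbut-2-ene
Product: 2 2,3-dimethylbut-2-en-1-ol
Conditions: SeO2 (10 mol%), t-BuOOH, CH2Cl2, rt
Reagents that add atoms: tert-butyl hydroperoxide, CC(C)(C)OO (terminal oxidant; the oxygen is passed on through SeO2, O=[Se]=O)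
Why: SeO2 allylic oxidation (ene reaction, then [2,3]-sigmatropic shift) returns the double bond to its original position, and all twelve allylic hydrogens of the symmetrical alkene are equivalent, so only this primary allylic alcohol should form.

Step 2
Reactants: 2 2,3-dimethylbut-2-en-1-ol
Product: 4 2,3-dimethylbut-2-en-1-yl diazoacetate, via bromoacetate ester 3 (not isolated)
Conditions: BrCH2COBr, NaHCO3, MeCN, 0 °C; then TsNHNHTs, DBU, THF, 0 °C
Reagents that add atoms: bromoacetyl bromide, BrCC(Br)=O; N,N'-ditosylhydrazine, Cc1ccc(cc1)S(=O)(=O)NNS(=O)(=O)c1ccc(C)cc1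
Why: O-acylation followed by N-alkylation of the ditosylhydrazide and double sulfinate elimination is a standard two-stage diazoacetate synthesis that tolerates the electron-rich alkene.

Step 3
Reactants: 4 2,3-dimethylbut-2-en-1-yl diazoacetate
Product: 5 (1R,5R)-5,6,6-trimethyl-3-oxabicyclo[3.1.0]hexan-2-one
Conditions: Rh2(4S-MPPIM)4 (1 mol%; dirhodium tetrakis[methyl (4S)-2-oxo-1-(3-phenylpropanoyl)imidazolidine-4-carboxylate]), CH2Cl2, reflux, slow addition of 4
Reagents that add atoms: none
Why: Intramolecular cyclopropanation by a chiral dirhodium carboxamidate carbenoid should close the necessarily cis-fused cyclopropane lactone, the catalyst choosing the alkene face and so fixing both ring-fusion centres, including the methyl-bearing quaternary carbon that becomes C1.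

Step 4
Reactants: 6 1,3,5-trifluorobenzene
Product: 7 1,3-bis(benzyloxy)-5-fluorobenzene
Conditions: BnOH (2.1 equiv), NaH (2.2 equiv), NMP, 0 → 100 °C
Reagents that add atoms: benzyl alcohol, OCc1ccccc1
Why: Two successive SNAr displacements of fluoride by benzyloxide should stop at the monofluoride because each alkoxy group deactivates the ring further.

Step 5
Reactants: 7 1,3-bis(benzyloxy)-5-fluorobenzene
Product: 8 1,5-bis(benzyloxy)-2-bromo-3-fluorobenzene
Conditions: NBS, MeCN, 0 °C → rt
Reagents that add atoms: N-bromosuccinimide, O=C1CCC(=O)N1Br
Why: Electrophilic aromatic bromination should go para to one benzyloxy group and ortho to the other, the carbon between the two benzyloxy groups being the more hindered site.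

Step 6
Reactants: 8 1,5-bis(benzyloxy)-2-bromo-3-fluorobenzene; 5 (1R,5R)-5,6,6-trimethyl-3-oxabicyclo[3.1.0]hexan-2-one
Product: 10 [2,4-bis(benzyloxy)-6-fluorophenyl][(1R,3R)-3-(hydroxymethyl)-2,2,3-trimethylcyclopropyl]methanone, via aryllithium 9 (not isolated)
Conditions: n-BuLi, THF, −78 °C; then 5, −78 °C; aq. NH4Cl
Reagents that add atoms: none
Why: Bromine–lithium exchange at −78 °C (faster than benzylic deprotonation and cold enough to hold back LiF loss to the aryne) gives an aryllithium whose addition to the lactone stops at the lithium lactolate, which collapses on quench to the cis hydroxy ketone without touching either cyclopropane stereocentre.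

Step 7
Reactants: 10 hydroxy ketone
Product: 11 (1R,3R)-3-[2,4-bis(benzyloxy)-6-fluorobenzoyl]-1,2,2-trimethylcyclopropane-1-carbaldehyde
Conditions: Dess–Martin periodinane, CH2Cl2, 0 °C → rt
Reagents that add atoms: none
Why: Dess–Martin oxidation of the primary alcohol (drawn from its open form, which equilibrates with the cyclic hemiketal) should give an aldehyde that has no α-hydrogen and therefore cannot epimerise.

Step 8
Reactants: 11 keto aldehyde
Product: 12 [2,4-bis(benzyloxy)-6-fluorophenyl]{(1R,3R)-3-[(1S)-1-hydroxybut-3-en-1-yl]-2,2,3-trimethylcyclopropyl}methanone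
Conditions: (−)-Ipc2BOMe, allylMgBr, Et2O, −78 °C → rt; then 11, −78 °C; NaOH, H2O2, 0 °C
Reagents that add atoms: allylmagnesium bromide, C=CC[Mg]Br
Why: Brown allylation with the (+)-α-pinene-derived reagent should add allyl to the aldehyde through a closed chair transition state under reagent control to set C2 as S, while the di-ortho-substituted aryl ketone is too hindered to react.

Step 9
Reactants: 12 homoallylic alcohol
Product: 13 cyclopropane-fused benzoxepinone (allyl on C2 cis to the CMe2 bridge)
Conditions: KOt-Bu, THF, 0 → 50 °C
Reagents that add atoms: none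
Why: Intramolecular SNAr: the potassium alkoxide displaces the fluoride that is activated by the ortho ketone, the cis cyclopropane holding the two arms within reach of a seven-membered ring, and no stereocentre is touched because neither the carbinol carbon nor the cyclopropane carbons are involved.

Step 10
Reactants: 13 cyclopropane-fused benzoxepinone
Product: 14 pentacyclic benzoxepinone (complete ring system of the target)
Conditions: SmI2 (20 mol%), Sm metal (20 mol%), THF, 55 °C, degassed
Reagents that add atoms: none
Why: Proposed new method: single-electron transfer from SmI2 to the benzoxepinone carbonyl gives a ketyl that opens the fused cyclopropane at the exocyclic C6–C7 bond (strain release, tertiary radical at C7, trivalent samarium enolate at C6); the C7 radical closes on the internal carbon of the allyl group (5-exo-trig, forming the C4–C7 bond and the first cyclopentane), and the primary radical at C5 rebounds onto the enolate carbon C6 (5-exo-trig onto the enolate C=C, completing the second cyclopentane and with it the six-membered ring of the bornane), after which the new ketyl returns its electron to trivalent samarium so that SmI2 turns over. The closest known reaction type is the SmI2-catalysed (or visible-light photocatalytic) radical-relay formal (3+2) cycloaddition of cyclopropyl ketones with alkenes, known in intermolecular and ring-fused intramolecular form; new here are the bridged mode, in which the alkene hangs from the cyclopropane carbon that keeps the radical arm, and the unactivated terminal alkene. C4 is set in the first closure by a chair-like transition state with the aryloxy substituent on C2 pseudo-equatorial, which places the CH2 radical cis to C6, and C6 is set in the rebound by the cis-fused seven-membered ring, which leaves only the endo,endo closure open; C1 and C2 come unchanged from 13. The step needs cleavage of C6–C7 rather than the ring-fusion bond C6–C1, which is secured by the better overlap of the exocyclic bond with the ketyl and by the fact that a C1 radical has no productive closure and should reclose, and it needs the stated face selectivity at C4, since the C4 epimer cannot rebound. The cyclopropane strain and the exchange of one C=C π bond for two C–C σ bonds pay for the strain of the bicyclo[2.2.1]heptane.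

Step 11
Reactants: 14 pentacyclic benzoxepinone
Product: 16 diphenol (target without isovaleryl and formyl groups), via benzylic alcohol 15 (not isolated)
Conditions: LiAlH4, THF, 0 °C → rt; aqueous work-up; then H2 (1 atm), Pd/C, EtOAc–AcOH, rt
Reagents that add atoms: none
Why: Hydride reduction of the ketone followed by hydrogenolysis: loss of the two benzyl ethers unmasks ortho and para hydroxyls that make the benzylic C–OH bond labile (quinone methide), so the same hydrogenation should take the carbinol down to CH2, while the aryl–O–C2 ether, which is not benzylic on its alkyl side, stays.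

Step 12
Reactants: 16 diphenol
Product: 17 isovaleryl diphenol (target without formyl group)
Conditions: i-BuCOCl, TiCl4, CH2Cl2, −20 °C → rt; aq. HCl
Reagents that add atoms: 3-methylbutanoyl chloride, CC(C)CC(Cl)=O
Why: Friedel–Crafts acylation (with Fries-type delivery from either O-acyl phenol) should take the ring carbon flanked by the two free hydroxyls, where the product ketone is chelated on both sides, in preference to the carbon next to the bulky bornyl ether oxygen.

Step 13
Reactants: 17 isovaleryl diphenol
Product: 18 CNP0246493.1 (target)
Conditions: Cl2CHOMe, TiCl4, CH2Cl2, −78 → 0 °C; aq. HCl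
Reagents that add atoms: dichloromethyl methyl ether, COC(Cl)Cl
Why: Rieche formylation can only attack the single remaining ring carbon, which is still activated by an ortho hydroxyl, an ortho ether oxygen and a para hydroxyl, and hydrolysis of the chloro ether should give the aldehyde.

**Compound list**
1 | 2,3-dimethylbut-2-ene | CC(C)=C(C)C | starting material
2 | 2,3-dimethylbut-2-en-1-ol | CC(C)=C(C)CO | intermediate
3 | 2,3-dimethylbut-2-en-1-yl bromoacetate | CC(C)=C(C)COC(=O)CBr | intermediate (not isolated)
4 | 2,3-dimethylbut-2-en-1-yl diazoacetate | CC(C)=C(C)COC(=O)C=[N+]=[N-] | intermediate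
5 | (1R,5R)-5,6,6-trimethyl-3-oxabicyclo[3.1.0]hexan-2-one (cis-fused; CH next to C=O, methyl-bearing quaternary carbon next to OCH2) | O=C1OC[C@]2(C)[C@H]1C2(C)C | intermediate
6 | 1,3,5-trifluorobenzene | Fc1cc(F)cc(F)c1 | starting material
7 | 1,3-bis(benzyloxy)-5-fluorobenzene | Fc1cc(OCc2ccccc2)cc(OCc2ccccc2)c1 | intermediate
8 | 1,5-bis(benzyloxy)-2-bromo-3-fluorobenzene | Fc1cc(OCc2ccccc2)cc(OCc2ccccc2)c1Br | intermediate
9 | [2,4-bis(benzyloxy)-6-fluorophenyl]lithium | [Li]c1c(F)cc(OCc2ccccc2)cc1OCc1ccccc1 | intermediate (not isolated)
10 | [2,4-bis(benzyloxy)-6-fluorophenyl][(1R,3R)-3-(hydroxymethyl)-2,2,3-trimethylcyclopropyl]methanone (aroyl and CH2OH cis) | OC[C@]1(C)[C@H](C(=O)c2c(F)cc(OCc3ccccc3)cc2OCc2ccccc2)C1(C)C | intermediate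
11 | (1R,3R)-3-[2,4-bis(benzyloxy)-6-fluorobenzoyl]-1,2,2-trimethylcyclopropane-1-carbaldehyde | O=C[C@]1(C)[C@H](C(=O)c2c(F)cc(OCc3ccccc3)cc2OCc2ccccc2)C1(C)C | intermediate
12 | [2,4-bis(benzyloxy)-6-fluorophenyl]{(1R,3R)-3-[(1S)-1-hydroxybut-3-en-1-yl]-2,2,3-trimethylcyclopropyl}methanone | C=CC[C@H](O)[C@]1(C)[C@H](C(=O)c2c(F)cc(OCc3ccccc3)cc2OCc2ccccc2)C1(C)C | intermediate
13 | (2S)-2-allyl-6,8-bis(benzyloxy)-3-methyl-3,4-dihydro-1-benzoxepin-5(2H)-one with a C(CH3)2 bridge joining C3 and C4 (cis-fused gem-dimethylcyclopropane; allyl and the C(CH3)2 carbon on the same face of the seven-membered ring) | c1c(OCc4ccccc4)cc2c(c1OCc1ccccc1)C(=O)[C@@H]1C(C)(C)[C@]1(C)[C@H](CC=C)O2 | intermediate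
14 | ring system of the target (bornane bridged from 2-endo-O to 6-endo-C by the aryl ring) with C=O in place of the benzylic CH2, benzyloxy in place of both phenolic OH, H in place of the isovaleryl and formyl groups | c1c(OCc4ccccc4)cc2c(c1OCc1ccccc1)C(=O)[C@@H]1C[C@@H]3C[C@H](O2)[C@@]1(C)C3(C)C | intermediate
15 | as 14 with CH(OH) in place of C=O (carbinol configuration not fixed; the centre is removed in the same step) | c1c(OCc4ccccc4)cc2c(c1OCc1ccccc1)C(O)[C@@H]1C[C@@H]3C[C@H](O2)[C@@]1(C)C3(C)C | intermediate (not isolated)
16 | the target without its isovaleryl and formyl groups (two free phenols, benzylic CH2) | c1c(O)cc2c(c1O)C[C@@H]1C[C@@H]3C[C@H](O2)[C@@]1(C)C3(C)C | intermediate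
17 | the target without its formyl group (isovaleryl between the two phenols) | CC(C)CC(=O)c1c(O)cc2c(c1O)C[C@@H]1C[C@@H]3C[C@H](O2)[C@@]1(C)C3(C)C | intermediate
18 | CNP0246493.1 | CC(C)CC(=O)c1c(O)c(C=O)c2c(c1O)C[C@@H]1C[C@@H]3C[C@H](O2)[C@@]1(C)C3(C)C | target

**Step count and risks**
Total steps: 13. Longest linear sequence: 11 (steps 1–3 and 6–13; the aryl branch, steps 4–5, joins at step 6).

Steps most likely to fail:

1. Step 10 (proposed new method). What may go wrong: the first closure may take the other alkene face, giving a C4 epimer that cannot rebound and is lost by reduction, which drains the catalyst; the ring-fusion bond C6–C1 may open instead, giving a C1 radical that can expel the aryloxide; or electron return to the unopened ketyl may outrun ring opening. Fallback with known chemistry, from 13 back to 14: iodotrimethylsilane in CH2Cl2 at −78 °C should open the cyclopropyl ketone by homoconjugate addition to the silyl enol ether tertiary iodide F1, which is hydrolysed on work-up to the γ-iodo ketone F2. Iodine-atom-transfer radical cyclisation (hexabutylditin, light, benzene) should then close the same 5-exo ring and leave the chain-carrying iodine on C5 in the primary iodide F3, from which a wrong C4 epimer can be separated. KOt-Bu in THF finally alkylates the ketone enolate intramolecularly at C6 with the iodide and gives 14.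

2. Step 9. What may go wrong: reversible addition of the alkoxide to the neighbouring carbonyl (five-membered hemiketal) switches off the activation of the fluoroarene, or substitution on the electron-rich ring is too slow. Fallback, from 12 back to 14, makes the ether after the bornane instead of before it: TESOTf and 2,6-lutidine give the silyl ether F4, and the SmI2-catalysed relay of step 10, run in its open-chain form, should give the bornane F5 (2-endo silyloxy, 6-exo aroyl, from rebound away from the silyloxy group). TBAF in THF then removes the silyl group to give the alcohol F6; epimerisation at C6 through the enolate leads to the endo ketone F7, in which the rigid bicycle holds the C2 alkoxide and the fluoroarene within bonding distance, and substitution of fluoride gives 14.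

3. Step 12. What may go wrong: attack at the other free ring carbon (between a phenol and the ring oxygen), double acylation, or Lewis-acid ionisation of the secondary alkyl aryl ether. Fallback, from 16 back to 17, fixes the site by directed metalation: MOMCl and i-Pr2NEt give the bis(methoxymethyl) ether F8; n-BuLi and TMEDA in THF at 0 °C lithiate the carbon between the two OMOM groups, and N-methoxy-N-methyl-3-methylbutanamide gives the ketone F9; HCl in MeOH removes both MOM groups and gives 17.

Further compounds
F1 | step 10 | silyl enol ether tertiary iodide (seven-membered ring C=C–OSiMe3, CMe2I on C1) | c1c(OCc4ccccc4)cc2c(c1OCc1ccccc1)C(O[Si](C)(C)C)=C[C@](C)(C(C)(C)I)[C@H](CC=C)O2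
F2 | step 10 | γ-iodo ketone (ring-opened benzoxepinone, CMe2I and methyl on C1, allyl on C2) | c1c(OCc4ccccc4)cc2c(c1OCc1ccccc1)C(=O)C[C@](C)(C(C)(C)I)[C@H](CC=C)O2
F3 | step 10 | primary iodide (cyclopentane cis-fused to the benzoxepinone, CH2I on C4 cis to C6) | c1c(OCc4ccccc4)cc2c(c1OCc1ccccc1)C(=O)C[C@@]1(C)[C@@H](O2)C[C@@H](CI)C1(C)C
F4 | step 9 | triethylsilyl ether of 12 | C=CC[C@H](O[Si](CC)(CC)CC)[C@]1(C)[C@H](C(=O)c2c(F)cc(OCc3ccccc3)cc2OCc2ccccc2)C1(C)C
F5 | step 9 | 6-exo-[2,4-bis(benzyloxy)-6-fluorobenzoyl]-2-endo-(triethylsilyloxy)bornane | O=C(c1c(F)cc(OCc2ccccc2)cc1OCc1ccccc1)[C@H]1C[C@@H]2C[C@H](O[Si](CC)(CC)CC)[C@@]1(C)C2(C)C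
F6 | step 9 | 6-exo-[2,4-bis(benzyloxy)-6-fluorobenzoyl]bornan-2-endo-ol | O=C(c1c(F)cc(OCc2ccccc2)cc1OCc1ccccc1)[C@H]1C[C@@H]2C[C@H](O)[C@@]1(C)C2(C)C
F7 | step 9 | 6-endo-[2,4-bis(benzyloxy)-6-fluorobenzoyl]bornan-2-endo-ol | O=C(c1c(F)cc(OCc2ccccc2)cc1OCc1ccccc1)[C@@H]1C[C@@H]2C[C@H](O)[C@@]1(C)C2(C)C
F8 | step 12 | bis(methoxymethyl) ether of 16 | c1c(OCOC)cc2c(c1OCOC)C[C@@H]1C[C@@H]3C[C@H](O2)[C@@]1(C)C3(C)C
F9 | step 12 | bis(methoxymethyl) ether of 17 | CC(C)CC(=O)c1c(OCOC)cc2c(c1OCOC)C[C@@H]1C[C@@H]3C[C@H](O2)[C@@]1(C)C3(C)C
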